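If G is to leave D standing rather than burn it, what must the given numbers say, and how far from that does spring stand?

| setting | spring | dawn | autumn | noon |
|---|---|---|---|---|
| E | 0.0010 M | 0.0010 M | 0.0010 M | 0.0010 M |
| G | 0.01 mol% | 0.01 mol% | 0.01 mol% | 0.01 mol% |
| temperature | 25 °C | 55 °C | −5 °C | −35 °C |
| time | 50 s | 50 s | 50 s | 50 s |

* which flask leads in amount of D, in percent of the E charged ("all alike" within 1.5 percentage points) (spring / dawn / autumn / noon / all alike)
* how much D is there at the end, in percent of the E charged: spring
* how much D is there at the end, in percent of the E charged: dawn
* how much D is there at the end, in percent of the E charged: autumn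
* how much D is there at the end, in percent of the E charged: noon

- at 25 °C the constants are as listed, elsewhere as the activation energies make them

    G → J (k1 = 0.00228 s⁻¹, Ea1 = 248 kJ mol⁻¹)
    E + G → D + G, rate k2*[E]*[G]/(1 + ([E]/Km2)) (Km2 = 0.0673 mM, k2 = 1.43 × 10⁹ M⁻¹ s⁻¹, Ea2 = 8.00 kJ mol⁻¹)
    G + D → G + L (k3 = 1.38 × 10⁶ M⁻¹ s⁻¹, Ea3 = 18.0 kJ mol⁻¹)
    (constants at 25 °C)

G turns E into D, the same G turns D into L, and meanwhile G decays by itself to J, a form outside its working round. In spring, where the constants stand as listed, the charge of G is 1.00 × 10⁻⁷ M, and at the ceiling of its rate law E needs about 0.104 s, which is shorter than the run. After that, D falls as a pseudo-first-order decay with [G] as its driver. The half-life of G in spring, 5.07 min, is longer than the run, so I replace the curve of [G] by its value at mid-run, 94.5% of the charge. The true mean over the run is 94.5%, which agrees with it to the digits I carry.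

This gives 6.52 for the burn number, which is the constant of the step from D to L times the mean [G] times the time, and with D formed early in the run, D at the end is exp(−burn number) of the E charged, here in spring 0.148%. For the opposite outcome in spring, D surviving one half-life, the burn number would have to be 0.693, and spring stands 9.41 times above that; D's half-life at the full charge of G is 5.02 s, shorter than the run. Elsewhere I go no further by hand than this: from noon to dawn the decay of G speeds up by 8.3 × 10¹⁴, far more than the burning of D with its 12, so I look to dawn for a small burn number.

The forecast names dawn as leader, with 0.148% for spring, 54.7% for dawn, 4.7% for autumn and 33.1% for noon. Its spring figure matches mine, and for the three cooler flasks it holds that “E is gone in under a second”.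

The simulation puts dawn first with 54.7%, and 45% of the E is still there in that flask. Noon has 33.1%, autumn 4.70% and spring 0.148%.

In spring, the half-life of D by the step to L, 5.0 s at 0.0568 s, is shorter than the 50 s of the run, while [G] still stands at 89.2% of its charge at the end. In the neighbour of spring charged with 0.004 mol% of G, the same temperature keeps the same mean fraction, so the burn number becomes 2.61 and D should be 7.35%; the computed flask holds 7.42%.

The numbers are assumed; the result is computed.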